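**Retrosynthetic overview**

1. Numbering (aromadendrane): cyclopentane C1–C5, cycloheptane C1, C5–C10, cyclopropane C6–C7–C11, benzylic carbon C7′. The plan rests on the cycloheptane: the O–C1/H–C10 pair calls for a C1=C10 alkene and the C6–C7–C11 ring for a C6=C7 alkene, and this 1(10),6-diene is what a cis-dialkenylcyclopropane Cope rearrangement delivers.
2. Endgame disconnections: both CHO groups (Rieche), C11 with its two methyls (dibromocarbene, then Me2CuLi/MeI on C6=C7), and the oxepane O–C1 bond with H at C10 (cobalt hydride hydroalkoxylation of C1=C10).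
3. Key disconnection: C8–C9 of the cycloheptadiene, back to a 1-isopropenyl-6-exo-vinylbicyclo[3.1.0]hexane whose C1–C6 bond breaks.
4. That bicycle comes from a 1-acetylcyclopentene (aldol closure C1–C5) by ester-ylide cyclopropanation anti to C7′. C4 is set by two enolate alkylations of a dihydrocoumarin, and C7′ by asymmetric CuH reduction of a Pechmann coumarin.
5. Ring order: arene (bought) → lactone (temporary) → cyclopentane → sacrificial cyclopropane → cycloheptadiene → oxepane → gem-dimethylcyclopropane.

Key step: step 16

Remark: Ar1 = 2-hydroxy-4,6-bis(methoxymethoxy)phenyl and Ar2 = 2-(prop-2-enyloxy)-4,6-bis(methoxymethoxy)phenyl; α is the face of the cyclopentane that carries C7′, β the face of the C4 methyl.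
Remark: (S)-DTBM-SEGPHOS is written in step 3; the ligand antipode that delivers the 4R lactone 5 is the one meant.
Remark: the cis-dialkenylcyclopropane 20 is assumed to survive cold isolation; any part that rearranges already in the flask of step 15 is 21 and is carried on.

**Route**

Step 1
Reactants: 1 phloroglucinol; 2 ethyl 5-methyl-3-oxohexanoate
Product: 3 5,7-dihydroxy-4-(2-methylpropyl)-2H-chromen-2-one
Conditions: MeSO3H (neat), 0 °C → rt
Reagents that add atoms: none
Why: Pechmann condensation, in which the electron-rich phenol is acylated by the ester and closes onto the ketone with loss of water, the symmetry of phloroglucinol leaving no regiochemical choice.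

Step 2
Reactants: 3 dihydroxycoumarin
Product: 4 5,7-bis(methoxymethoxy)-4-(2-methylpropyl)-2H-chromen-2-one
Conditions: MOMCl, i-Pr2NEt, CH2Cl2, 0 °C → rt
Reagents that add atoms: chloromethyl methyl ether, COCCl
Why: O-alkylation of both phenols as MOM acetals removes the acidic OH groups before the hydride and enolate steps.

Step 3
Reactants: 4 bis-MOM coumarin
Product: 5 (4R)-5,7-bis(methoxymethoxy)-4-(2-methylpropyl)-3,4-dihydro-2H-chromen-2-one
Conditions: Cu(OAc)2·H2O (5 mol%), (S)-DTBM-SEGPHOS (5.5 mol%), (EtO)2MeSiH, t-BuOH, toluene, 0 °C → rt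
Reagents that add atoms: none
Why: Ligand-controlled CuH asymmetric conjugate reduction of a β,β-disubstituted unsaturated lactone, in which the chiral bisphosphine–copper hydride adds H to one face of the β-carbon and so sets C7′, while t-BuOH protonates the copper enolate and limits 1,2-reduction.

Step 4
Reactants: 5 dihydrocoumarin
Product: 6 (3R,4R)-3-methyl-5,7-bis(methoxymethoxy)-4-(2-methylpropyl)-3,4-dihydro-2H-chromen-2-one (3,4-trans)
Conditions: LiN(SiMe3)2, THF, −78 °C; MeI, −78 → −40 °C
Reagents that add atoms: iodomethane, CI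
Why: Kinetic lactone enolate alkylation in which MeI enters anti to the pseudo-axial 4-isobutyl group, a centre that is re-enolised in step 5.

Step 5
Reactants: 6 methyl lactone
Product: 7 3-methyl-3-(prop-2-enyl) lactone, methyl cis and allyl trans to the 4-isobutyl group
Conditions: LiN(i-Pr)2, THF, −78 °C; allyl bromide, −78 → −50 °C
Reagents that add atoms: allyl bromide, C=CCBr
Why: Second enolate alkylation with a reactive allylic halide, which again enters anti to the 4-isobutyl group (1,2-induction in the six-membered lactone enolate) and thereby sets the quaternary C4 relative to C7′.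

Step 6
Reactants: 7 allyl methyl lactone; 8 but-3-en-2-one
Product: 9 3-methyl-3-[(2E)-4-oxopent-2-enyl] lactone
Conditions: 8 (5 equiv), second-generation Hoveyda–Grubbs catalyst RuCl2(H2IMes)(=CH-C6H4-2-O-i-Pr) (5 mol%), CH2Cl2, 40 °C
Reagents that add atoms: none
Why: Olefin cross-metathesis of a terminal alkene with an excess of an electron-poor enone gives the E-enone with C1, C10 and C14 in place and touches no stereocentre.

Step 7
Reactants: 9 enone lactone
Product: 10 3-methyl-3-(4-oxopentyl) lactone
Conditions: H2 (1 atm), Pd/C, EtOAc, rt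
Reagents that add atoms: none
Why: Heterogeneous hydrogenation saturates the conjugated C=C while the ketone, the aryl ester and the MOM acetals survive.

Step 8
Reactants: 10 keto lactone
Product: 11 2-methyl-2-(1-Ar1-3-methylbutyl)heptane-1,6-diol (C6 carbinol epimers)
Conditions: LiAlH4, THF, 0 °C → rt; aqueous work-up
Reagents that add atoms: none
Why: Hydride reduction opens the aryl ester to the phenol and the primary alcohol (C5) and reduces the ketone, whose carbinol configuration is irrelevant because it is re-oxidised.

Step 9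
Reactants: 11 phenol diol
Product: 12 2-methyl-2-(1-Ar2-3-methylbutyl)heptane-1,6-diol
Conditions: allyl bromide, K2CO3, DMF, rt
Reagents that add atoms: allyl bromide, C=CCBr
Why: Williamson etherification selective by acidity, since only the phenol is deprotonated by carbonate, which puts a group removable under neutral conditions on the oxygen that later becomes the ether O.

Step 10
Reactants: 12 allyl ether diol
Product: 13 2-methyl-2-(1-Ar2-3-methylbutyl)-6-oxoheptanal
Conditions: Dess–Martin periodinane (3 equiv), CH2Cl2, 0 °C → rt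
Reagents that add atoms: none
Why: Dess–Martin oxidation of both alcohols gives the keto aldehyde, whose α-quaternary aldehyde cannot epimerise or enolise.

Step 11
Reactants: 13 keto aldehyde
Product: 15 1-[3-methyl-3-(1-Ar2-3-methylbutyl)cyclopent-1-en-1-yl]ethanone, via aldol adduct 14 (not isolated)
Conditions: KOH (0.5 equiv), MeOH, rt → 50 °C
Reagents that add atoms: none
Why: Intramolecular aldol condensation in which the non-enolisable aldehyde C5 is the only electrophile and C1 of the methyl ketone the only nucleophile that closes a five-membered ring, dehydration then giving the conjugated acetylcyclopentene.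

Step 12
Reactants: 15 acetylcyclopentene
Product: 16 ethyl 1-acetyl-4-methyl-4-(1-Ar2-3-methylbutyl)bicyclo[3.1.0]hexane-6-exo-carboxylate, cyclopropane on the face of the C4 methyl
Conditions: (ethoxycarbonylmethyl)dimethylsulfonium bromide, DBU, CHCl3, rt → 50 °C
Reagents that add atoms: (ethoxycarbonylmethyl)dimethylsulfonium bromide, CCOC(=O)C[S+](C)C.[Br-]
Why: Michael-initiated ring closure (Corey–Chaykovsky-type cyclopropanation) with the ester-stabilised sulfonium ylide, which adds to C5 anti to the bulky C7′ substituent on C4 before the C1 enolate closes on C6 with loss of Me2S, so that C5 and C1 are set with the necessarily cis ring fusion and the ester settles exo, away from the cyclopentane and its C4 methyl.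

Step 13
Reactants: 16 keto ester
Product: 17 1-(1-hydroxyethyl)-6-exo-(hydroxymethyl)bicyclo[3.1.0]hexane diol (carbinol epimers)
Conditions: LiAlH4, THF, 0 °C; aqueous work-up
Reagents that add atoms: none
Why: Hydride reduction of ester and ketone gives the 1,4-diol without touching the ring stereocentres, the new carbinol centre being removed again in step 14.

Step 14
Reactants: 17 diol
Product: 18 1-acetyl-4-methyl-4-(1-Ar2-3-methylbutyl)bicyclo[3.1.0]hexane-6-exo-carbaldehyde
Conditions: (COCl)2, DMSO, CH2Cl2, −78 °C; Et3N, −78 → −20 °C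
Reagents that add atoms: none
Why: Swern oxidation activates both hydroxyl groups before base is added, so the cis-1,4-diol is oxidised to the keto aldehyde without passing through a lactol that would end as the lactone.

Step 15
Reactants: 18 keto aldehyde
Product: 20 6-exo-ethenyl-4-methyl-1-(prop-1-en-2-yl)-4-(1-Ar2-3-methylbutyl)bicyclo[3.1.0]hexane, via vinyl ketone 19 (not isolated)
Conditions: Ph3PCH3Br (4 equiv), KN(SiMe3)2 (3.8 equiv), THF, −78 °C → rt; work-up and chromatography at or below 0 °C
Reagents that add atoms: methyltriphenylphosphonium bromide, C[P+](c1ccccc1)(c1ccccc1)c1ccccc1.[Br-]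
Why: Double Wittig methylenation, the aldehyde reacting at −78 °C and the cyclopropyl methyl ketone on warming, which installs C8 and C9 without changing any stereocentre.

Step 16
Reactants: 20 cis-dialkenylcyclopropane
Product: 21 3,8-dimethyl-3-(1-Ar2-3-methylbutyl)-1,2,3,3a,6,7-hexahydroazulene (1(10),6-diene in aromadendrane numbering, H5 retained)
Conditions: toluene (degassed, BHT), 60 °C
Reagents that add atoms: none
Why: Thermal Cope ([3,3]-sigmatropic) rearrangement of a cis-1,2-dialkenylcyclopropane: the isopropenyl group on C1 and the vinyl group on C6 fold over the three-membered ring on the side of H5 into a boat transition state, C8–C9 forms as C1–C6 breaks, and the π bonds move to C1=C10 and C6=C7. The closest known reaction is the cis-divinylcyclopropane to cyclohepta-1,4-diene rearrangement as applied to vinyl-substituted bicyclo[3.1.0]hexanes for hydroazulene synthesis. The seven-membered ring (C1, C5, C6, C7, C8, C9, C10) closes by ring expansion of the cyclopropane inside the six-atom pericyclic array, a concerted suprafacial process in which no exo or endo choice arises, and both new ring alkenes are cis by the boat geometry. No stereocentre is made: C5 keeps its configuration because none of its bonds belongs to the array, while C1 and C6 become sp2. The step needs the C6 vinyl cis (exo) to the C1 isopropenyl group, which the exo ester of step 12 and the fixed cis ring fusion secure, and an endo epimer would stay unchanged at this temperature. Release of cyclopropane strain drives the step and no reagent is present, so the MOM and allyl ethers are untouched.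

Step 17
Reactants: 21 hydroazulene diene
Product: 22 3,8-dimethyl-3-(1-Ar1-3-methylbutyl)-1,2,3,3a,6,7-hexahydroazulene (free ortho phenol)
Conditions: Pd(PPh3)4 (5 mol%), morpholine, THF, rt, under argon
Reagents that add atoms: none
Why: Palladium-catalysed allyl transfer (Tsuji–Trost deallylation) to morpholine frees only the ortho phenol under neutral conditions, so the acid-sensitive skipped diene and the MOM acetals are not exposed to acid.

Step 18
Reactants: 22 phenol diene
Product: 23 oxepane-bridged tetracycle with C6=C7 (bis-MOM ether; O on C1 α, cis to H5 and C7′; C10 methyl cis to O)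
Conditions: Co(C36H52N2O2) salen complex (5 mol%; ligand N,N′-bis(3,5-di-tert-butylsalicylidene)-1,2-cyclohexanediamine, divalent cobalt), N-fluoro-2,4,6-trimethylpyridinium tetrafluoroborate, PhSiH3, PhCF3, 0 °C → rt
Reagents that add atoms: none
Why: Mukaiyama-type cobalt hydride hydrogen-atom-transfer hydroalkoxylation with radical–polar crossover, in which H is given to C10 of the tetrasubstituted alkene from the β face left open by the aryl group, the tertiary C1 radical is oxidised at cobalt and captured by the tethered phenol on the α face (seven-membered ring closure cis to C7′), so that C1 and C10 are set by net anti addition while the C1 radical cannot undergo the hydride shift from C5 that a free cation would suffer and the slower cis-disubstituted C6=C7 is left alone.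

Step 19
Reactants: 23 oxepane alkene
Product: 24 11,11-dibromo cyclopropane (bis-MOM ether)
Conditions: CHBr3, KOt-Bu, pentane, 0 °C → rt
Reagents that add atoms: bromoform, BrC(Br)Br
Why: Dibromocarbene [2+1] addition to the only remaining alkene from the α face syn to the small pseudo-axial H5, the β face being covered by the folded C9–C10–C1 segment or by the C4 quaternary centre in the accessible ring conformers, which sets C6 and C7.

Step 20
Reactants: 24 dibromocyclopropane
Product: 25 11,11-dimethyl cyclopropane (bis-MOM ether of 26)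
Conditions: Me2CuLi (from MeLi, CuI; excess), Et2O, −78 → −20 °C; MeI, −20 °C → rt
Reagents that add atoms: lithium dimethylcuprate, [Li+].C[Cu-]C; iodomethane, CI
Why: Cuprate gem-dimethylation of a gem-dibromocyclopropane (bromine–copper exchange, methyl shift from copper to carbon, then alkylation of the cyclopropylcopper by MeI), which creates no stereocentre because C11 carries two identical groups.

Step 21
Reactants: 25 bis-MOM ether
Product: 26 bis-deformyl target (diphenol)
Conditions: HCl, MeOH, rt → 40 °C
Reagents that add atoms: none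
Why: Acid-catalysed acetal exchange with methanol removes both aryl MOM groups under conditions mild enough for the tertiary aryl ether and the cyclopropane.

Step 22
Reactants: 26 diphenol
Product: 27 target CNP0189833.2
Conditions: Cl2CHOMe, TiCl4, CH2Cl2, −78 → 0 °C; then H2O, 0 °C
Reagents that add atoms: dichloromethyl methyl ether, COC(Cl)Cl; water, O
Why: Rieche formylation at the two open ring positions, each activated by three oxygen substituents and directed by the titanium phenoxides, with hydrolysis of the chloro ether adducts giving both aldehydes.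

**Compound list**

1 | phloroglucinol | Oc1cc(O)cc(O)c1 | starting material
2 | ethyl 5-methyl-3-oxohexanoate | CCOC(=O)CC(=O)CC(C)C | starting material
3 | 5,7-dihydroxy-4-(2-methylpropyl)-2H-chromen-2-one | CC(C)CC1=CC(=O)Oc2cc(O)cc(O)c12 | intermediate
4 | 5,7-bis(methoxymethoxy)-4-(2-methylpropyl)-2H-chromen-2-one | CC(C)CC1=CC(=O)Oc2cc(OCOC)cc(OCOC)c12 | intermediate
5 | (4R)-5,7-bis(methoxymethoxy)-4-(2-methylpropyl)-3,4-dihydro-2H-chromen-2-one | CC(C)C[C@@H]1CC(=O)Oc2cc(OCOC)cc(OCOC)c12 | intermediate
6 | (3R,4R)-3-methyl-5,7-bis(methoxymethoxy)-4-(2-methylpropyl)-3,4-dihydro-2H-chromen-2-one | CC(C)C[C@@H]1[C@@H](C)C(=O)Oc2cc(OCOC)cc(OCOC)c12 | intermediate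
7 | 3-methyl-3-(prop-2-enyl)-5,7-bis(methoxymethoxy)-4-(2-methylpropyl)-3,4-dihydro-2H-chromen-2-one, methyl cis and allyl trans to isobutyl | CC(C)C[C@@H]1[C@@](C)(CC=C)C(=O)Oc2cc(OCOC)cc(OCOC)c12 | intermediate
8 | but-3-en-2-one | CC(=O)C=C | starting material
9 | 3-methyl-3-[(2E)-4-oxopent-2-enyl] lactone, configuration as 7 | CC(C)C[C@@H]1[C@@](C)(C/C=C/C(C)=O)C(=O)Oc2cc(OCOC)cc(OCOC)c12 | intermediate
10 | 3-methyl-3-(4-oxopentyl) lactone, configuration as 7 | CC(C)C[C@@H]1[C@@](C)(CCCC(C)=O)C(=O)Oc2cc(OCOC)cc(OCOC)c12 | intermediate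
11 | 2-methyl-2-(1-Ar1-3-methylbutyl)heptane-1,6-diol, C6 carbinol epimers | CC(C)C[C@@H](c1c(O)cc(OCOC)cc1OCOC)[C@](C)(CO)CCCC(C)O | intermediate
12 | 2-methyl-2-(1-Ar2-3-methylbutyl)heptane-1,6-diol | CC(C)C[C@@H](c1c(OCC=C)cc(OCOC)cc1OCOC)[C@](C)(CO)CCCC(C)O | intermediate
13 | 2-methyl-2-(1-Ar2-3-methylbutyl)-6-oxoheptanal | CC(C)C[C@@H](c1c(OCC=C)cc(OCOC)cc1OCOC)[C@](C)(C=O)CCCC(C)=O | intermediate
14 | 1-[2-hydroxy-3-methyl-3-(1-Ar2-3-methylbutyl)cyclopentyl]ethanone (aldol adduct, new centres undefined) | CC(C)C[C@@H](c1c(OCC=C)cc(OCOC)cc1OCOC)[C@@]1(C)CCC(C(C)=O)C1O | intermediate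
15 | 1-[3-methyl-3-(1-Ar2-3-methylbutyl)cyclopent-1-en-1-yl]ethanone | CC(C)C[C@@H](c1c(OCC=C)cc(OCOC)cc1OCOC)[C@@]1(C)CCC(C(C)=O)=C1 | intermediate
16 | ethyl 1-acetyl-4-methyl-4-(1-Ar2-3-methylbutyl)bicyclo[3.1.0]hexane-6-exo-carboxylate, cyclopropane syn to the C4 methyl | CC(C)C[C@@H](c1c(OCC=C)cc(OCOC)cc1OCOC)[C@@]1(C)CC[C@]2(C(C)=O)[C@@H](C(=O)OCC)[C@H]12 | intermediate
17 | 1-(1-hydroxyethyl)-6-exo-(hydroxymethyl)-4-methyl-4-(1-Ar2-3-methylbutyl)bicyclo[3.1.0]hexane, carbinol epimers | CC(C)C[C@@H](c1c(OCC=C)cc(OCOC)cc1OCOC)[C@@]1(C)CC[C@]2(C(C)O)[C@@H](CO)[C@H]12 | intermediate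
18 | 1-acetyl-4-methyl-4-(1-Ar2-3-methylbutyl)bicyclo[3.1.0]hexane-6-exo-carbaldehyde | CC(C)C[C@@H](c1c(OCC=C)cc(OCOC)cc1OCOC)[C@@]1(C)CC[C@]2(C(C)=O)[C@@H](C=O)[C@H]12 | intermediate
19 | 1-acetyl-6-exo-ethenyl-4-methyl-4-(1-Ar2-3-methylbutyl)bicyclo[3.1.0]hexane | CC(C)C[C@@H](c1c(OCC=C)cc(OCOC)cc1OCOC)[C@@]1(C)CC[C@]2(C(C)=O)[C@@H](C=C)[C@H]12 | intermediate
20 | 6-exo-ethenyl-4-methyl-1-(prop-1-en-2-yl)-4-(1-Ar2-3-methylbutyl)bicyclo[3.1.0]hexane | CC(C)C[C@@H](c1c(OCC=C)cc(OCOC)cc1OCOC)[C@@]1(C)CC[C@]2(C(C)=C)[C@@H](C=C)[C@H]12 | intermediate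
21 | 3,8-dimethyl-3-(1-Ar2-3-methylbutyl)-1,2,3,3a,6,7-hexahydroazulene | CC(C)C[C@@H](c1c(OCC=C)cc(OCOC)cc1OCOC)[C@@]1(C)CCC2=C(C)CCC=C[C@H]12 | intermediate
22 | 3,8-dimethyl-3-(1-Ar1-3-methylbutyl)-1,2,3,3a,6,7-hexahydroazulene | CC(C)C[C@@H](c1c(O)cc(OCOC)cc1OCOC)[C@@]1(C)CCC2=C(C)CCC=C[C@H]12 | intermediate
23 | oxepane-bridged tetracycle with C6=C7, bis-MOM ether (O–C1 α, H5 α, C10 methyl cis to O) | CC(C)C[C@H]1c2c(OCOC)cc(OCOC)cc2O[C@]23CC[C@@]1(C)[C@H]2C=CCC[C@@H]3C | intermediate
24 | 11,11-dibromo cyclopropane, bis-MOM ether (C11 α, syn to H5) | CC(C)C[C@H]1c2c(OCOC)cc(OCOC)cc2O[C@]23CC[C@@]1(C)[C@H]2[C@H]1[C@@H](CC[C@@H]3C)C1(Br)Br | intermediate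
25 | 11,11-dimethyl cyclopropane, bis-MOM ether of 26 | CC(C)C[C@H]1c2c(OCOC)cc(OCOC)cc2O[C@]23CC[C@@]1(C)[C@H]2[C@H]1[C@@H](CC[C@@H]3C)C1(C)C | intermediate
26 | bis-deformyl target (diphenol) | CC(C)C[C@H]1c2c(O)cc(O)cc2O[C@]23CC[C@@]1(C)[C@H]2[C@H]1[C@@H](CC[C@@H]3C)C1(C)C | intermediate
27 | CNP0189833.2 | CC(C)C[C@H]1c2c(O)c(C=O)c(O)c(C=O)c2O[C@]23CC[C@@]1(C)[C@H]2[C@H]1[C@@H](CC[C@@H]3C)C1(C)C | target

**Step count and risks**

Total step count: 22. Longest linear sequence: 22 steps (1 → 27; compound 8 is bought and enters in step 6).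

Steps most likely to fail:

1. Step 18. Hydrogen-atom transfer to the hindered tetrasubstituted C1=C10 bond may be slow, so that alkene isomerisation or elimination after the radical–polar crossover outruns ring closure. Delivery of H to C10 may also not be fully β-selective. The fallback sets out from 22 and returns at 23. The phenol is cyclised by electrophilic selenium instead, with N-(phenylselanyl)phthalimide and catalytic camphorsulfonic acid in CH2Cl2 at −40 °C. The seleniranium ion should form on the open β face of the more electron-rich alkene and be opened at C1 by the phenol from the α face, giving the 10β-phenylselanyl oxepane F1. Bu3SnH with AIBN in toluene at 80 °C then replaces selenium by hydrogen through the tertiary C10 radical, which should take H anti to the neighbouring aryloxy group and give 23.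

2. Step 12. Conjugate addition of the stabilised ylide at C5, which sits next to the quaternary C4, may be slow and reversible, giving low conversion. Facial or exo selectivity may also erode. The fallback sets out from 15 and returns at 17, and delivers the carbene through a tether. Luche reduction (NaBH4, CeCl3·7H2O, MeOH, −40 °C) should give the allylic alcohol F2. Acylation with glyoxylic acid chloride p-toluenesulfonylhydrazone (PhNMe2, then Et3N, CH2Cl2, 0 °C) should give the allylic diazoacetate F3. Slow addition of F3 to Rh2(OAc)4 in CH2Cl2 should close the cyclopropane-fused γ-lactone F4 by intramolecular cyclopropanation. The tether forces the C6 carbonyl cis to C10 (exo), and the carbene should add anti to C7′. LiAlH4 in THF opens F4 to diol 17.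

3. Step 22. TiCl4 and the HCl it releases may ionise the tertiary C1–O aryl ether or open the gem-dimethylcyclopropane, and the second formylation may stall on the deactivated ring. The fallback sets out from 25 and returns at 27, and brings in the formyl carbons by halogen–metal exchange. NBS (2.1 equiv, CH2Cl2, 0 °C) should brominate both open ring positions to give the dibromoarene F5. t-BuLi (THF, −78 °C) followed by DMF should give the bis-MOM dialdehyde F6. Brief treatment with HCl in MeOH at rt removes the MOM groups, which are activated by the ortho formyl groups, to give 27.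

**Further compounds**

F1 | step 18 | 10β-phenylselanyl oxepane (bis-MOM ether, C6=C7 retained) | CC(C)C[C@H]1c2c(OCOC)cc(OCOC)cc2O[C@]23CC[C@@]1(C)[C@H]2C=CCC[C@@]3(C)[Se]c1ccccc1
F2 | step 12 | 1-[3-methyl-3-(1-Ar2-3-methylbutyl)cyclopent-1-en-1-yl]ethanol (carbinol epimers) | CC(C)C[C@@H](c1c(OCC=C)cc(OCOC)cc1OCOC)[C@@]1(C)CCC(C(C)O)=C1
F3 | step 12 | diazoacetate of F2 | CC(C)C[C@@H](c1c(OCC=C)cc(OCOC)cc1OCOC)[C@@]1(C)CCC(C(C)OC(=O)C=[N+]=[N-])=C1
F4 | step 12 | cyclopropane-fused γ-lactone (C10–O–C7(=O)–C6, cyclopropane C1–C5–C6 syn to the C4 methyl) | CC(C)C[C@@H](c1c(OCC=C)cc(OCOC)cc1OCOC)[C@@]1(C)CC[C@]2(C(C)OC3=O)[C@@H]3[C@H]12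
F5 | step 22 | 3′,5′-dibromo derivative of 25 | CC(C)C[C@H]1c2c(OCOC)c(Br)c(OCOC)c(Br)c2O[C@]23CC[C@@]1(C)[C@H]2[C@H]1[C@@H](CC[C@@H]3C)C1(C)C
F6 | step 22 | bis-MOM ether of 27 | CC(C)C[C@H]1c2c(OCOC)c(C=O)c(OCOC)c(C=O)c2O[C@]23CC[C@@]1(C)[C@H]2[C@H]1[C@@H](CC[C@@H]3C)C1(C)C
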